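**Retrosynthetic overview** (core numbering: C1 lactone C=O, C2, C3 ring-fusion CH–O, C4 ring-fusion C–Me, C5 CH2, C6 C(Me)(chain); chain C7–C18)
1. The (E,E)-phenyldiene is made last by a Horner–Wadsworth–Emmons reaction at C15=C16; the C15 aldehyde comes from a terminal alkene carried through the route.
2. The γ-lactone is the last ring formed: iodolactonization of a C1 carboxamide onto the C4=C5 alkene of a 2,5-dihydrofuran sets C4 cis to C3, and the iodide is then removed.
3. The key C2–C3 bond and the C3 stereocentre come from an Eschenmoser–Claisen [3,3] rearrangement of a 2,3-dihydrofuran-3-ol, with 1,3-chirality transfer from a C5–OH that is erased in the same step.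
4. The oxolane ring is formed first, as a γ-lactone that is reduced and dehydrated to the cyclic enol ether; C6 is set by Cram-chelate MeMgBr addition next to the C5–OH.
5. The C5–OH is the only purchased stereocentre, from (R)-α-hydroxy-γ-butyrolactone; it relays to C6 and C3, and C3 then fixes C4.

Assumption: (R)-α-hydroxy-γ-butyrolactone (catalogue compound, made from D-malic acid), 10-bromodec-1-ene and diethyl cinnamylphosphonate are taken as commercial. The route is a proposal and has not been run.

**Route**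

Step 1
Reactants: 1, (R)-α-hydroxy-γ-butyrolactone; 2, 10-bromodec-1-ene (as its Grignard reagent)
Product: 3, (3R)-1,3-dihydroxytetradec-13-en-4-one (in equilibrium with its cyclic hemiketal)
Conditions: MeNH(OMe)·HCl, i-PrMgCl, THF, −20 °C; then dec-9-enylMgBr (from 2, Mg, THF), −20 → 0 °C, one pot; aq. NH4Cl
Reagents that add atoms: dec-9-en-1-ylmagnesium bromide, C=CCCCCCCCC[Mg]Br (from 2)
Why: Lactone aminolysis to the Weinreb amide followed by Grignard addition stops at the ketone through the stable chelated tetrahedral intermediate; the α-alkoxide prevents enolization, so C5 is untouched.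

Step 2
Reactants: 3
Product: 4, (3R,4S)-4-methyltetradec-13-ene-1,3,4-triol
Conditions: MeMgBr (5 equiv), THF, −78 → 0 °C
Reagents that add atoms: methylmagnesium bromide, C[Mg]Br
Why: Cram-chelate addition: the magnesium α-alkoxide locks C5–O syn to the C6 carbonyl and methyl attacks anti to the C4 chain, giving the vicinal diol (C6 S, methyl on the same side as the C5–OH once the ring is closed).

Step 3
Reactants: 4
Product: 5, (4R,5S)-5-(dec-9-en-1-yl)-4-hydroxy-5-methyloxolan-2-one
Conditions: TEMPO (0.2 equiv), PhI(OAc)2 (2.5 equiv), CH2Cl2, rt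
Reagents that add atoms: none
Why: Chemoselective TEMPO oxidation of the primary alcohol gives the aldehyde, which closes onto the tertiary OH as a lactol and is oxidized on to the γ-lactone; the hindered secondary OH and the alkene are left alone.

Step 4
Reactants: 5
Product: 6, (3R,4R,5S)-5-(dec-9-en-1-yl)-4-hydroxy-3,5-dimethyloxolan-2-one
Conditions: LDA (2.3 equiv), THF, −78 → −40 °C; MeI, −78 °C
Reagents that add atoms: iodomethane, CI
Why: Fráter–Seebach-type alkylation of the β-alkoxide/enolate dianion; the alkoxide cannot β-eliminate and methyl enters trans to it (this centre becomes sp2 in step 7, so its configuration does not matter).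

Step 5
Reactants: 6
Product: 7, (3R,4R,5S)-4-[(tert-butyldimethylsilyl)oxy]-5-(dec-9-en-1-yl)-3,5-dimethyloxolan-2-one
Conditions: TBSOTf, 2,6-lutidine, CH2Cl2, −20 → 0 °C
Reagents that add atoms: tert-butyldimethylsilyl triflate, CC(C)(C)[Si](C)(C)OS(=O)(=O)C(F)(F)F
Why: Silylation of the hindered secondary alcohol so that only the lactol OH is activated in step 7.

Step 6
Reactants: 7
Product: 8, (3R,4R,5S)-4-[(tert-butyldimethylsilyl)oxy]-5-(dec-9-en-1-yl)-3,5-dimethyloxolan-2-ol (anomer mixture)
Conditions: DIBAL-H (1.2 equiv), CH2Cl2, −78 °C; Rochelle salt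
Reagents that add atoms: none
Why: Partial reduction of a γ-lactone to the lactol; the silyl ether and alkene are inert.

Step 7
Reactants: 8
Product: 9, tert-butyl{[(2S,3R)-2-(dec-9-en-1-yl)-2,4-dimethyl-2,3-dihydrofuran-3-yl]oxy}dimethylsilane
Conditions: MsCl, Et3N (excess), CH2Cl2, −40 °C → reflux
Reagents that add atoms: none
Why: Lactol mesylation and elimination through the oxocarbenium ion gives the cyclic enol ether C3=C4; the quaternary C6 blocks aromatization to a furan.

Step 8
Reactants: 9
Product: 10, (2S,3R)-2-(dec-9-en-1-yl)-2,4-dimethyl-2,3-dihydrofuran-3-ol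
Conditions: TBAF, THF, 0 °C → rt; Et3N-deactivated silica
Reagents that add atoms: none
Why: Fluoride desilylation under basic conditions that the acid-labile enol ether tolerates.

Step 9 (key step)
Reactants: 10
Product: 11, 2-[(2S,5S)-5-(dec-9-en-1-yl)-3,5-dimethyl-2,5-dihydrofuran-2-yl]-N,N-dimethylacetamide
Conditions: MeC(OMe)2NMe2 (6 equiv), xylenes, 130–140 °C, MeOH distilled off
Reagents that add atoms: N,N-dimethylacetamide dimethyl acetal, CC(OC)(OC)N(C)C
Why: Eschenmoser–Claisen [3,3] rearrangement: the ketene N,O-acetal on the C5 oxygen delivers CH2CONMe2 to C3 on the same ring face (suprafacial), setting C3 (S) cis to the C6 methyl while C5 becomes sp2 (C4=C5).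

Step 10
Reactants: 11
Product: 12, (3aS,5S,6R,6aR)-5-(dec-9-en-1-yl)-6-iodo-5,6a-dimethyltetrahydrofuro[3,2-b]furan-2(3H)-one
Conditions: I2 (2 equiv), THF–H2O, 0 °C → rt, dark; aq. Na2S2O3
Reagents that add atoms: iodine, II; water, O
Why: 5-exo iodolactonization of the γ,δ-unsaturated amide: the amide oxygen attacks the tertiary C4 anti to the iodonium and the C3 tether forces the cis ring fusion (C4 set); water hydrolyses the iminium ether, and the isolated terminal alkene reacts much more slowly.

Step 11
Reactants: 12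
Product: 13, (3aS,5S,6aS)-5-(dec-9-en-1-yl)-5,6a-dimethyltetrahydrofuro[3,2-b]furan-2(3H)-one
Conditions: Bu3SnH (1.5 equiv), AIBN (cat.), PhMe (0.2 M), 80 °C
Reagents that add atoms: none
Why: Radical deiodination restores the C5 methylene without touching a stereocentre; the high stannane concentration outruns any β-acyloxy radical shift.

Step 12
Reactants: 13
Product: 14, (3aS,5S,6aS)-5,6a-dimethyl-5-(9-oxononyl)tetrahydrofuro[3,2-b]furan-2(3H)-one
Conditions: O3, CH2Cl2, −78 °C; then PPh3
Reagents that add atoms: ozone, [O-][O+]=O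
Why: Ozonolysis with reductive work-up of the only remaining alkene gives the C15 aldehyde.

Step 13
Reactants: 14; 15, diethyl [(2E)-3-phenylprop-2-en-1-yl]phosphonate
Product: 16, plakortone P, (3aS,5S,6aS)-5,6a-dimethyl-5-[(9E,11E)-12-phenyldodeca-9,11-dien-1-yl]tetrahydrofuro[3,2-b]furan-2(3H)-one
Conditions: 15, LiHMDS, THF, −78 °C; then 14, −78 °C → rt
Reagents that add atoms: none beyond reactant 15 (CCOP(=O)(OCC)C/C=C/c1ccccc1)
Why: Horner–Wadsworth–Emmons olefination with the allylic phosphonate anion forms the new C15=C16 bond E-selectively and keeps the styryl E geometry; the preformed anion reacts with the aldehyde faster than it deprotonates the lactone.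

**Compound list**
1 | (R)-α-hydroxy-γ-butyrolactone, (3R)-3-hydroxyoxolan-2-one | O[C@@H]1CCOC1=O | starting material
2 | 10-bromodec-1-ene | C=CCCCCCCCCBr | starting material
3 | (3R)-1,3-dihydroxytetradec-13-en-4-one | OCC[C@@H](O)C(=O)CCCCCCCCC=C | intermediate
4 | (3R,4S)-4-methyltetradec-13-ene-1,3,4-triol | OCC[C@@H](O)[C@@](C)(O)CCCCCCCCC=C | intermediate
5 | (4R,5S)-5-(dec-9-en-1-yl)-4-hydroxy-5-methyloxolan-2-one | O=C1C[C@@H](O)[C@](C)(CCCCCCCCC=C)O1 | intermediate
6 | (3R,4R,5S)-5-(dec-9-en-1-yl)-4-hydroxy-3,5-dimethyloxolan-2-one | O=C1[C@H](C)[C@@H](O)[C@](C)(CCCCCCCCC=C)O1 | intermediate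
7 | (3R,4R,5S)-4-(TBS-oxy)-5-(dec-9-en-1-yl)-3,5-dimethyloxolan-2-one | O=C1[C@H](C)[C@@H](O[Si](C)(C)C(C)(C)C)[C@](C)(CCCCCCCCC=C)O1 | intermediate
8 | (3R,4R,5S)-4-(TBS-oxy)-5-(dec-9-en-1-yl)-3,5-dimethyloxolan-2-ol (anomers) | OC1[C@H](C)[C@@H](O[Si](C)(C)C(C)(C)C)[C@](C)(CCCCCCCCC=C)O1 | intermediate
9 | tert-butyl{[(2S,3R)-2-(dec-9-en-1-yl)-2,4-dimethyl-2,3-dihydrofuran-3-yl]oxy}dimethylsilane | CC1=CO[C@@](C)(CCCCCCCCC=C)[C@@H]1O[Si](C)(C)C(C)(C)C | intermediate
10 | (2S,3R)-2-(dec-9-en-1-yl)-2,4-dimethyl-2,3-dihydrofuran-3-ol | CC1=CO[C@@](C)(CCCCCCCCC=C)[C@@H]1O | intermediate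
11 | 2-[(2S,5S)-5-(dec-9-en-1-yl)-3,5-dimethyl-2,5-dihydrofuran-2-yl]-N,N-dimethylacetamide | CN(C)C(=O)C[C@@H]1O[C@@](C)(CCCCCCCCC=C)C=C1C | intermediate
12 | (3aS,5S,6R,6aR)-5-(dec-9-en-1-yl)-6-iodo-5,6a-dimethyltetrahydrofuro[3,2-b]furan-2(3H)-one | C[C@]1(CCCCCCCCC=C)[C@@H](I)[C@]2(C)OC(=O)C[C@@H]2O1 | intermediate
13 | (3aS,5S,6aS)-5-(dec-9-en-1-yl)-5,6a-dimethyltetrahydrofuro[3,2-b]furan-2(3H)-one | C[C@]1(CCCCCCCCC=C)C[C@]2(C)OC(=O)C[C@@H]2O1 | intermediate
14 | (3aS,5S,6aS)-5,6a-dimethyl-5-(9-oxononyl)tetrahydrofuro[3,2-b]furan-2(3H)-one | C[C@]1(CCCCCCCCC=O)C[C@]2(C)OC(=O)C[C@@H]2O1 | intermediate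
15 | diethyl [(2E)-3-phenylprop-2-en-1-yl]phosphonate | CCOP(=O)(OCC)C/C=C/c1ccccc1 | starting material
16 | plakortone P | C[C@]1(CCCCCCCC/C=C/C=C/c2ccccc2)C[C@]2(C)OC(=O)C[C@@H]2O1 | target

**Totals**
Total steps: 13. Longest linear sequence: 13 (from 1).

**Three steps most likely to fail, with fallbacks**
1. Step 9 (Claisen on a hindered, acid-labile dihydrofuranol; slow ketene-aminal formation or Ferrier-type decomposition). Fallback: Tsuji–Trost C-alkylation instead of a sigmatropic step. Convert 10 to its methyl carbonate and treat with Pd(PPh3)4 and sodium dimethyl malonate; attack at C3 occurs with net retention, on the same face. Krapcho decarboxylation then gives the ester for the same iodolactonization.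
2. Step 2 (the ketone is masked as a hemiketal; chelate selectivity at C6). Fallback: swap the roles and the control element. Make the α-silyloxy methyl ketone (MeMgBr on the Weinreb amide, bulky silyl ether on the C5–OH) and add dec-9-enyllithium/CeCl3 under non-chelating Felkin–Anh control, which should favour the same C5/C6 diastereomer.
3. Step 7 (lactol dehydration to the trisubstituted enol ether). Fallback: make the enol ether from the lactone enolate instead. Treat 7 with KHMDS and PhNTf2 to give the cyclic ketene-acetal triflate, then reduce it with Pd(PPh3)4 and Bu3SnH to give 9 directly.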